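**Retrosynthetic overview**

1. Target 19 (labdane numbering: carboxyl C17 on C8, CH2O = C15) ⇐ salt resolution and fluoride cleavage of racemic silylethyl ester 16 ⇐ shift of a C6=C7 bond into conjugation ⇐ intramolecular Diels–Alder reaction of the acyclic, achiral tetraene ester 14, which makes C5–C10 and C8–C9 in one operation.
2. Enabling feature: ring B is a cyclohexene with the carboxyl on C8. Moving its C7=C8 bond to C6=C7 shows it as the cycloadduct of a 2,4-dienoate (C5=C6–C7=C8–CO2R) with the C9=C10 alkene. C5 and C10 are also the fusion atoms of ring A (joined by C1–C4), so the cycloaddition is intramolecular, and the cis C10–CH3/C9 side chain is the E-alkene of a geranyl unit.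
3. 14 ⇐ vinylogous Horner–Wadsworth–Emmons reaction of aldehyde 10 with phosphonate 13; 10 ⇐ copper-catalysed coupling of Grignard reagent 8 (C2–C5 with the gem-dimethyl group, from lactone 4) with allylic bromide 3 ⇐ allylic oxidation of commercial geranyl isobutyrate 1 (C1, C9–C16, C20 and the ester).
4. Ring order: no ring exists before step 11; rings A and B are closed together. Both new bonds join carbons of like polarity, hence a thermal pericyclic union; the racemate is resolved at the end.

Key step: step 11

Assumption: the route is written for the enantiomer of 1-phenylethylamine whose less soluble salt with racemic acid 17 contains the (5S,9R,10S)-acid.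

**Route**

Step 1
Reactants: 1 geranyl isobutyrate, (2E)-3,7-dimethylocta-2,6-dien-1-yl 2-methylpropanoate
Product: 2 (2E,6E)-8-hydroxy-3,7-dimethylocta-2,6-dien-1-yl 2-methylpropanoate
Conditions: SeO2 (0.1 equiv), tBuOOH (70% aq.), salicylic acid (cat.), CH2Cl2, 23 °C
Reagents that add atoms: tert-butyl hydroperoxide, CC(C)(C)OO
Why: Riley allylic oxidation should attack the terminal gem-dimethyl alkene (the other alkene is deactivated by the allylic ester) and, through the ene/[2,3]-sigmatropic sequence, oxidise only the methyl group trans to the chain, giving the E-allylic alcohol.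

Step 2
Reactants: 2 (2E,6E)-8-hydroxy-3,7-dimethylocta-2,6-dien-1-yl 2-methylpropanoate
Product: 3 (2E,6E)-8-bromo-3,7-dimethylocta-2,6-dien-1-yl 2-methylpropanoate
Conditions: CBr4, PPh3, CH2Cl2, 0 °C
Reagents that add atoms: carbon tetrabromide, BrC(Br)(Br)Br
Why: Appel bromination of a primary allylic alcohol under neutral conditions should give the primary bromide without allylic transposition or loss of the E geometry.

Step 3
Reactants: 4 3,3-dimethyloxolan-2-one (α,α-dimethyl-γ-butyrolactone)
Product: 5 ethyl 4-bromo-2,2-dimethylbutanoate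
Conditions: HBr (g), EtOH, 0 → 23 °C
Reagents that add atoms: hydrogen bromide, Br; ethanol, CCO
Why: Acid-mediated lactone opening, in which bromide attacks the unhindered O–CH2 carbon (SN2) and the acid is trapped by Fischer esterification, the quaternary α-carbon excluding elimination.

Step 4
Reactants: 5 ethyl 4-bromo-2,2-dimethylbutanoate
Product: 6 4-bromo-2,2-dimethylbutanal
Conditions: iBu2AlH (1.05 equiv), CH2Cl2, −78 °C; then MeOH, aq. KNaC4H4O6
Reagents that add atoms: none
Why: Partial reduction with iBu2AlH, where the aluminium hemiacetal of the hindered α,α-disubstituted ester should survive at −78 °C until work-up and the alkyl bromide is inert.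

Step 5
Reactants: 6 4-bromo-2,2-dimethylbutanal
Product: 7 4-bromo-1,1-dimethoxy-2,2-dimethylbutane
Conditions: HC(OMe)3, MeOH, pTsOH (cat.), 23 °C
Reagents that add atoms: trimethyl orthoformate, COC(OC)OC
Why: Acid-catalysed acetalisation with orthoformate as water scavenger masks the non-enolisable aldehyde for the Grignard step.

Step 6
Reactants: 7 4-bromo-1,1-dimethoxy-2,2-dimethylbutane; 3 (2E,6E)-8-bromo-3,7-dimethylocta-2,6-dien-1-yl 2-methylpropanoate
Product: 9 (2E,6E)-12,12-dimethoxy-3,7,11,11-tetramethyldodeca-2,6-dien-1-yl 2-methylpropanoate, via Grignard reagent 8 (not isolated)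
Conditions: Mg, THF, 40 °C; then 3, Li2CuCl4 (3 mol%), THF, −78 → 0 °C
Reagents that add atoms: none
Why: Kochi-type copper-catalysed Grignard coupling, in which fast α-substitution at the primary allylic bromide at low temperature should outrun addition to the hindered isobutyrate and keep the E-alkene.

Step 7
Reactants: 9 (2E,6E)-12,12-dimethoxy-3,7,11,11-tetramethyldodeca-2,6-dien-1-yl 2-methylpropanoate
Product: 10 (2E,6E)-3,7,11,11-tetramethyl-12-oxododeca-2,6-dien-1-yl 2-methylpropanoate
Conditions: 1 M HCl, THF, 23 °C
Reagents that add atoms: water, O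
Why: Mild aqueous-acid hydrolysis of the dimethyl acetal, which the allylic ester and the trisubstituted alkenes should tolerate.

Step 8
Reactants: 11 ethyl (2E)-4-(diethoxyphosphoryl)but-2-enoate (triethyl 4-phosphonocrotonate)
Product: 12 (2E)-4-(diethoxyphosphoryl)but-2-enoic acid
Conditions: LiOH·H2O (1.0 equiv), THF/H2O, 0 °C; then 1 M HCl
Reagents that add atoms: lithium hydroxide, [Li+].[OH-]
Why: Selective saponification of the carboxylic ester, the dialkyl phosphonate esters being inert to one equivalent of hydroxide at 0 °C.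

Step 9
Reactants: 12 (2E)-4-(diethoxyphosphoryl)but-2-enoic acid
Product: 13 2-(trimethylsilyl)ethyl (2E)-4-(diethoxyphosphoryl)but-2-enoate
Conditions: Me3SiCH2CH2OH, DCC, DMAP (cat.), CH2Cl2, 0 → 23 °C
Reagents that add atoms: 2-(trimethylsilyl)ethanol, C[Si](C)(C)CCO
Why: Steglich esterification installs a fluoride-labile ester that stays orthogonal to the isobutyrate until the end.

Step 10
Reactants: 10 (2E,6E)-3,7,11,11-tetramethyl-12-oxododeca-2,6-dien-1-yl 2-methylpropanoate; 13 2-(trimethylsilyl)ethyl (2E)-4-(diethoxyphosphoryl)but-2-enoate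
Product: 14 2-(trimethylsilyl)ethyl (2E,4E,10E,14E)-6,6,10,14-tetramethyl-16-[(2-methylpropanoyl)oxy]hexadeca-2,4,10,14-tetraenoate
Conditions: LiN(SiMe3)2, THF, −78 °C; then 10, −78 → 0 °C
Reagents that add atoms: none
Why: Vinylogous Horner–Wadsworth–Emmons olefination of a non-enolisable neopentyl-type aldehyde should give the 4E bond (the 2E bond comes from the reagent), and any 2Z isomer is harmless because C8 is levelled in step 11.

Step 11
Reactants: 14 2-(trimethylsilyl)ethyl (2E,4E,10E,14E)-6,6,10,14-tetramethyl-16-[(2-methylpropanoyl)oxy]hexadeca-2,4,10,14-tetraenoate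
Product: 16 racemic 2-(trimethylsilyl)ethyl 15-(2-methylpropanoyloxy)labda-7,13E-dien-17-oate (rel-5S,9R,10S), via cycloadduct 15 (not isolated)
Conditions: PhMe (0.01 M), BHT (cat.), degassed, sealed tube, 180 °C; then DBU, 80 °C
Reagents that add atoms: none
Why: Thermal concerted [4+2] cycloaddition, a type 1 intramolecular Diels–Alder reaction of a 1,7,9-decatriene with the (2E,4E)-dienoate as diene and the unactivated trisubstituted alkene as dienophile, whose closest precedent is the thermal cyclisation of 2,4-dienoates tethered to unactivated alkenes at 160–200 °C; both new bonds join carbons of like polarity (ester α-carbon C8 with the nucleophilic alkene carbon C9, ester δ-carbon C5 with the cation-stabilising carbon C10), so the tether-enforced pericyclic path is used and Lewis acids, which would steer the alkene towards Markovnikov cation–olefin closure, are left out. Ring B is closed by the cycloaddition itself (six-membered cyclohexene) and ring A at the same time through the C1–C4 tether in the fused mode (six-membered, chair-like tether, helped by the gem-dimethyl group, which also blocks 1,5-hydrogen shifts of the diene). The cis relation of C10–CH3 and the C9 side chain follows stereospecifically from the E geometry of the dienophile, and the trans ring fusion (C5–H anti to C10–CH3) is expected from the tether-exo chair transition state, in which diene and dienophile are both equatorial on the forming ring A, whereas the cis-fused alternatives place the dienophile carbon or the diene axial or need a boat tether. C8 is formed as an sp3 centre and is deliberately erased: DBU should convert both C8 epimers, and adducts from any 2Z-dienoate, through the dienolate into the one conjugated C7=C8 ester, the non-acidic C9 centre being untouched. The selectivities needed are trans ring fusion, secured by the tether conformation, and reaction at the proximal alkene only, secured by ring size, since the C13=C14 alkene could only close a ring of ten or more atoms. Nothing in the substrate controls the absolute sense, so 16 is racemic and is resolved in steps 13 and 14.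

Step 12
Reactants: 16 racemic 2-(trimethylsilyl)ethyl 15-(2-methylpropanoyloxy)labda-7,13E-dien-17-oate
Product: 17 racemic 15-(2-methylpropanoyloxy)labda-7,13E-dien-17-oic acid
Conditions: Bu4NF, THF, 0 → 23 °C; then aq. HCl to pH 3
Reagents that add atoms: none
Why: Fluoride attacks silicon and the β-silylethyl ester fragments (loss of ethylene and Me3SiF), so the hindered conjugated carboxylate should be released without touching the isobutyrate.

Step 13
Reactants: 17 racemic 15-(2-methylpropanoyloxy)labda-7,13E-dien-17-oic acid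
Product: 18 1-phenylethylammonium (5S,9R,10S)-15-(2-methylpropanoyloxy)labda-7,13E-dien-17-oate
Conditions: PhCH(CH3)NH2 (1.0 equiv, whichever enantiomer crystallises the (5S,9R,10S)-acid), EtOAc/hexane, 60 → 4 °C; recrystallise to constant rotation
Reagents that add atoms: 1-phenylethylamine, CC(N)c1ccccc1
Why: Classical resolution, in which the two diastereomeric ammonium salts differ in solubility and the less soluble one is brought to purity by recrystallisation, fixing the absolute configuration at C5, C9 and C10.

Step 14
Reactants: 18 1-phenylethylammonium (5S,9R,10S)-15-(2-methylpropanoyloxy)labda-7,13E-dien-17-oate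
Product: 19 (5S,9R,10S)-15-(2-methylpropanoyloxy)labda-7,13E-dien-17-oic acid (target)
Conditions: 1 M HCl, Et2O/H2O, 0 °C
Reagents that add atoms: none
Why: Acid–base partition liberates the free acid without touching any stereocentre or the allylic ester.

**Compound list** (racemates are written as both enantiomers joined by a dot; the SMILES in step 13 and for 18 omit the configuration of the single-enantiomer amine)

1 | geranyl isobutyrate, (2E)-3,7-dimethylocta-2,6-dien-1-yl 2-methylpropanoate | CC(C)=CCC/C(C)=C/COC(=O)C(C)C | starting material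
2 | (2E,6E)-8-hydroxy-3,7-dimethylocta-2,6-dien-1-yl 2-methylpropanoate | OC/C(C)=C/CC/C(C)=C/COC(=O)C(C)C | intermediate
3 | (2E,6E)-8-bromo-3,7-dimethylocta-2,6-dien-1-yl 2-methylpropanoate | BrC/C(C)=C/CC/C(C)=C/COC(=O)C(C)C | intermediate
4 | 3,3-dimethyloxolan-2-one | CC1(C)CCOC1=O | starting material
5 | ethyl 4-bromo-2,2-dimethylbutanoate | CCOC(=O)C(C)(C)CCBr | intermediate
6 | 4-bromo-2,2-dimethylbutanal | O=CC(C)(C)CCBr | intermediate
7 | 4-bromo-1,1-dimethoxy-2,2-dimethylbutane | COC(OC)C(C)(C)CCBr | intermediate
8 | (4,4-dimethoxy-3,3-dimethylbutyl)magnesium bromide | COC(OC)C(C)(C)CC[Mg]Br | intermediate (not isolated)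
9 | (2E,6E)-12,12-dimethoxy-3,7,11,11-tetramethyldodeca-2,6-dien-1-yl 2-methylpropanoate | COC(OC)C(C)(C)CCC/C(C)=C/CC/C(C)=C/COC(=O)C(C)C | intermediate
10 | (2E,6E)-3,7,11,11-tetramethyl-12-oxododeca-2,6-dien-1-yl 2-methylpropanoate | O=CC(C)(C)CCC/C(C)=C/CC/C(C)=C/COC(=O)C(C)C | intermediate
11 | ethyl (2E)-4-(diethoxyphosphoryl)but-2-enoate | CCOC(=O)/C=C/CP(=O)(OCC)OCC | starting material
12 | (2E)-4-(diethoxyphosphoryl)but-2-enoic acid | OC(=O)/C=C/CP(=O)(OCC)OCC | intermediate
13 | 2-(trimethylsilyl)ethyl (2E)-4-(diethoxyphosphoryl)but-2-enoate | C[Si](C)(C)CCOC(=O)/C=C/CP(=O)(OCC)OCC | intermediate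
14 | 2-(trimethylsilyl)ethyl (2E,4E,10E,14E)-6,6,10,14-tetramethyl-16-[(2-methylpropanoyl)oxy]hexadeca-2,4,10,14-tetraenoate | C[Si](C)(C)CCOC(=O)/C=C/C=C/C(C)(C)CCC/C(C)=C/CC/C(C)=C/COC(=O)C(C)C | intermediate
15 | racemic 2-(trimethylsilyl)ethyl 15-(2-methylpropanoyloxy)labda-6,13E-dien-17-oate, 5α-H, 9α-H, 10β-CH3 relative configuration (8β-ester drawn; the 8α-epimer may accompany it) | C/C(=C\COC(=O)C(C)C)CC[C@H]1[C@@H](C(=O)OCC[Si](C)(C)C)C=C[C@H]2C(C)(C)CCC[C@]12C.C/C(=C\COC(=O)C(C)C)CC[C@@H]1[C@H](C(=O)OCC[Si](C)(C)C)C=C[C@@H]2C(C)(C)CCC[C@@]12C | intermediate (not isolated)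
16 | racemic 2-(trimethylsilyl)ethyl 15-(2-methylpropanoyloxy)labda-7,13E-dien-17-oate (rel-5S,9R,10S) | C/C(=C\COC(=O)C(C)C)CC[C@H]1C(C(=O)OCC[Si](C)(C)C)=CC[C@H]2C(C)(C)CCC[C@]12C.C/C(=C\COC(=O)C(C)C)CC[C@@H]1C(C(=O)OCC[Si](C)(C)C)=CC[C@@H]2C(C)(C)CCC[C@@]12C | intermediate
17 | racemic 15-(2-methylpropanoyloxy)labda-7,13E-dien-17-oic acid | C/C(=C\COC(=O)C(C)C)CC[C@H]1C(C(=O)O)=CC[C@H]2C(C)(C)CCC[C@]12C.C/C(=C\COC(=O)C(C)C)CC[C@@H]1C(C(=O)O)=CC[C@@H]2C(C)(C)CCC[C@@]12C | intermediate
18 | 1-phenylethylammonium (5S,9R,10S)-15-(2-methylpropanoyloxy)labda-7,13E-dien-17-oate | C/C(=C\COC(=O)C(C)C)CC[C@H]1C(C(=O)[O-])=CC[C@H]2C(C)(C)CCC[C@]12C.CC([NH3+])c1ccccc1 | intermediate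
19 | (5S,9R,10S)-15-(2-methylpropanoyloxy)labda-7,13E-dien-17-oic acid | C/C(=C\COC(=O)C(C)C)CC[C@H]1C(C(=O)O)=CC[C@H]2C(C)(C)CCC[C@]12C | target

**Step count and risks**

Total step count: 14. Longest linear sequence: 10 steps (steps 3, 4, 5, 6, 7, 10, 11, 12, 13, 14).

Step 11 (riskiest). The cycloaddition may be slow enough at 180 °C that thermal decomposition of the dienoate competes, and the preference for the trans-fused transition state may be eroded at that temperature. The fallback carries the diene terminus at the aldehyde level, which makes the diene more electron-poor and should allow a lower temperature. It sets out from aldehyde 10 and comes back at acid 17. A Wittig reaction of 10 with Ph3P=CHCHO (PhMe, 80 °C) should give the (E)-enal F1, and a second one the (E,E)-dienal F2. Heating F2 (PhMe, about 140 °C, BHT) should give the racemic β,γ-unsaturated aldehyde cycloadduct F3, which DBU conjugates in the same pot to the racemic enal F4. Pinnick oxidation (NaClO2, NaH2PO4, 2-methyl-2-butene, tBuOH/H2O) of F4 then gives 17, with no carboxyl protecting group needed.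

Step 13. The two diastereomeric salts may fail to crystallise or may co-crystallise, so that no enrichment results. The fallback separates the enantiomers by chromatography at the ester stage instead. It sets out from racemic ester 16 and comes back at target 19. Preparative chromatography on a chiral stationary phase (cellulose tris(3,5-dimethylphenylcarbamate), supercritical CO2/iPrOH) should give the (5S,9R,10S)-silylethyl ester F5, whose absolute configuration is to be assigned by a crystal structure of a salt of the derived acid. Treatment of F5 with Bu4NF as in step 12 gives 19 directly.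

Step 6. The Grignard reagent may add to the isobutyrate carbonyl or substitute the C15 allylic ester, and some SN2' attack at the bromide may occur. The fallback replaces the organomagnesium by a sulfone-stabilised carbanion. It sets out from bromoacetal 7 (with bromide 3) and comes back at acetal 9. Displacement of 7 with PhSO2Na (DMF, 60 °C) should give the sulfone F6. Deprotonation (n-BuLi, THF, −78 °C) and alkylation with 3 should give the racemic α-alkylated sulfone F7. Reductive desulfonylation (sodium amalgam Na/Hg, Na2HPO4, MeOH/THF, −20 °C) then gives 9.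

**Further compounds**

F1 | step 11 | (2E,6E,12E)-3,7,11,11-tetramethyl-14-oxotetradeca-2,6,12-trien-1-yl 2-methylpropanoate | O=C/C=C/C(C)(C)CCC/C(C)=C/CC/C(C)=C/COC(=O)C(C)C
F2 | step 11 | (2E,6E,12E,14E)-3,7,11,11-tetramethyl-16-oxohexadeca-2,6,12,14-tetraen-1-yl 2-methylpropanoate | O=C/C=C/C=C/C(C)(C)CCC/C(C)=C/CC/C(C)=C/COC(=O)C(C)C
F3 | step 11 | racemic 15-(2-methylpropanoyloxy)labda-6,13E-dien-17-al, 5α-H, 9α-H, 10β-CH3 relative configuration (8β-formyl drawn) | C/C(=C\COC(=O)C(C)C)CC[C@H]1[C@@H](C=O)C=C[C@H]2C(C)(C)CCC[C@]12C.C/C(=C\COC(=O)C(C)C)CC[C@@H]1[C@H](C=O)C=C[C@@H]2C(C)(C)CCC[C@@]12C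
F4 | step 11 | racemic 15-(2-methylpropanoyloxy)labda-7,13E-dien-17-al (rel-5S,9R,10S) | C/C(=C\COC(=O)C(C)C)CC[C@H]1C(C=O)=CC[C@H]2C(C)(C)CCC[C@]12C.C/C(=C\COC(=O)C(C)C)CC[C@@H]1C(C=O)=CC[C@@H]2C(C)(C)CCC[C@@]12C
F5 | step 13 | 2-(trimethylsilyl)ethyl (5S,9R,10S)-15-(2-methylpropanoyloxy)labda-7,13E-dien-17-oate | C/C(=C\COC(=O)C(C)C)CC[C@H]1C(C(=O)OCC[Si](C)(C)C)=CC[C@H]2C(C)(C)CCC[C@]12C
F6 | step 6 | [(4,4-dimethoxy-3,3-dimethylbutyl)sulfonyl]benzene | COC(OC)C(C)(C)CCS(=O)(=O)c1ccccc1
F7 | step 6 | racemic (2E,6E)-9-(benzenesulfonyl)-12,12-dimethoxy-3,7,11,11-tetramethyldodeca-2,6-dien-1-yl 2-methylpropanoate | COC(OC)C(C)(C)C[C@H](S(=O)(=O)c1ccccc1)C/C(C)=C/CC/C(C)=C/COC(=O)C(C)C.COC(OC)C(C)(C)C[C@@H](S(=O)(=O)c1ccccc1)C/C(C)=C/CC/C(C)=C/COC(=O)C(C)C
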